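**Retrosynthetic overview**
1. Michaolide F ⇒ seco-alcohol 19. The last step forms C1–C14 by a visible-light HAT/photoredox macrocyclisation onto an α-(acetoxymethyl)butenolide; it closes the 14-ring, reveals the α-methylene group and sets C1 and C14.
2. 19 ⇒ epoxy aldehyde 14 + iodoacrylate 16. NHK alkenylation/lactonisation forms C1–C2 (Felkin control sets C2), and the C5 acetate is installed by Mitsunobu inversion.
3. 14 ⇒ (5S)-allylic alcohol 12 by hydroxyl-directed vanadium epoxidation (sets C3 and C4); 12 ⇒ dioxolanone 9 by MeLi addition, Wittig olefination and DIBAL reduction.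
4. 9 ⇒ L-malic acid acetonide 8 + dienyl iodide 6 by Ni-electrocatalytic decarboxylative alkenylation (C6–C7). Iodide 6 comes from two Negishi carboaluminations.
5. Ring order: epoxide → butenolide → 14-membered carbocycle. The only purchased stereocentre is C5 (L-malic acid); the other five are relayed from it.

Assumption (numbering): cembrane numbering is used. C1 = lactone β-CH, C2 = lactone O–CH, C3/C4 = epoxide, C5 = CHOAc, C14 = CHOH, C15–C17 = acrylate unit. The target is (1R,2S,3S,4S,5R,14R,7E,11E).

**Step 1**
Reactants: 1, tert-butyl(but-3-yn-1-yloxy)dimethylsilane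
Product: 2, (E)-tert-butyl[(4-iodo-3-methylbut-3-en-1-yl)oxy]dimethylsilane
Conditions: Me3Al, Cp2ZrCl2 (25 mol %), CH2Cl2, 0→23 °C; then I2, THF, −30 °C
Reagents that add atoms: trimethylaluminium, C[Al](C)C; iodine, II
Why: Negishi Zr-catalysed carboalumination adds Me–Al syn across the terminal alkyne (Me to the internal carbon), and iodinolysis with retention gives the E-trisubstituted C11=C12 unit.

**Step 2**
Reactants: 2; 3, (4-bromobut-1-yn-1-yl)trimethylsilane
Product: 4, (E)-tert-butyldimethyl{[3-methyl-8-(trimethylsilyl)oct-3-en-7-yn-1-yl]oxy}silane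
Conditions: 3, Zn, I2 (5 mol %), DMA, 80 °C; then 2, PdCl2(dppf) (2 mol %), THF, 23 °C
Reagents that add atoms: none
Why: Negishi sp3–sp2 cross-coupling forms C10–C11 with full retention of alkene geometry.

**Step 3**
Reactants: 4
Product: 5, (E)-tert-butyldimethyl[(3-methyloct-3-en-7-yn-1-yl)oxy]silane
Conditions: K2CO3, MeOH, 23 °C
Reagents that add atoms: none
Why: Base-mediated protodesilylation removes only the alkynyl TMS group, and the TBS ether is stable.

**Step 4**
Reactants: 5
Product: 6, tert-butyl{[(3E,7E)-8-iodo-3,7-dimethylocta-3,7-dien-1-yl]oxy}dimethylsilane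
Conditions: Me3Al, Cp2ZrCl2 (25 mol %), CH2Cl2, 0→23 °C; then I2, THF, −30 °C
Reagents that add atoms: trimethylaluminium, C[Al](C)C; iodine, II
Why: A second Negishi carboalumination/iodination sets the E-C7=C8 alkene; the existing trisubstituted alkene is inert.

**Step 5**
Reactants: 7, L-(S)-malic acid
Product: 8, (S)-2-(2,2-dimethyl-5-oxo-1,3-dioxolan-4-yl)acetic acid
Conditions: 2,2-dimethoxypropane, PPTS (cat.), 23 °C
Reagents that add atoms: 2,2-dimethoxypropane, COC(C)(C)OC
Why: Acetonide (dioxolanone) formation engages only the α-hydroxy acid, frees the β-CO2H, activates the future C4 carbonyl and leaves the stereocentre (future C5) untouched.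

**Step 6**
Reactants: 8; 6
Product: 9, (S)-5-[(2E,6E)-9-(tert-butyldimethylsilyloxy)-3,7-dimethylnona-2,6-dien-1-yl]-2,2-dimethyl-1,3-dioxolan-4-one
Conditions: 8, N-hydroxyphthalimide, DIC, DMAP (cat.), DMF, 23 °C; then 6, NiCl2·6H2O (10 mol %), 2,2′-bipyridine (10 mol %), AgNO3 (0.3 equiv), undivided cell, (+)Mg/(−)RVC, constant current, ~3 F/mol, 23 °C
Reagents that add atoms: none
Why: In this Ni-electrocatalytic decarboxylative alkenylation (redox-active ester/alkenyl iodide cross-electrophile coupling), cathodic fragmentation gives the primary C6 radical, which alkenyl-nickel captures with retention of E geometry, while the adjacent C5 stereocentre is not involved.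

**Step 7**
Reactants: 9
Product: 10, (3S,5E,9E)-12-(tert-butyldimethylsilyloxy)-3-hydroxy-6,10-dimethyldodeca-5,9-dien-2-one
Conditions: MeLi (1.1 equiv), THF, −78 °C; AcOH quench
Reagents that add atoms: methyllithium, [Li]C
Why: MeLi adds 1,2 to the activated dioxolanone carbonyl; the cyclic lithium hemiketal survives at −78 °C and collapses only on quench (loss of acetone) to the α-hydroxy methyl ketone without over-addition.

**Step 8**
Reactants: 10
Product: 11, ethyl (2E,4S,6E,10E)-13-(tert-butyldimethylsilyloxy)-4-hydroxy-3,7,11-trimethyltrideca-2,6,10-trienoate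
Conditions: Ph3P=CHCO2Et, toluene, 70 °C
Reagents that add atoms: (carbethoxymethylene)triphenylphosphorane, CCOC(=O)C=P(c1ccccc1)(c1ccccc1)c1ccccc1
Why: Wittig olefination of the activated α-hydroxy ketone with a stabilised ylide gives the E-C3=C4 enoate, and any Z isomer lactonises to a butenolide that is removed by chromatography.

**Step 9**
Reactants: 11
Product: 12, (2E,4S,6E,10E)-13-(tert-butyldimethylsilyloxy)-3,7,11-trimethyltrideca-2,6,10-triene-1,4-diol
Conditions: DIBAL-H (3.5 equiv), CH2Cl2, −78 °C; Rochelle salt
Reagents that add atoms: none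
Why: DIBAL reduces the enoate 1,2 to the allylic alcohol without touching the alkenes or the silyl ether.

**Step 10**
Reactants: 12
Product: 13, (3S,4S,5S)-3,4-epoxy-2,5-diol (trans epoxide configured as in the target, C5 epimeric, C14-OTBS)
Conditions: VO(acac)2 (3 mol %), t-BuOOH (1.1 equiv, decane), CH2Cl2, −10→0 °C
Reagents that add atoms: tert-butyl hydroperoxide, CC(C)(C)OO
Why: In this hydroxyl-directed vanadium epoxidation only the doubly allylic C3=C4 alkene reacts. A(1,2) strain places H5 next to the C4 methyl, so oxygen arrives on the O5 face, anti to the C6 chain, whichever hydroxyl binds vanadium, and this gives the erythro epoxy alcohol.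

**Step 11**
Reactants: 13
Product: 14, (3R,4S,5S)-3,4-epoxy-5-hydroxy-C2-aldehyde (same spatial arrangement as 13; the C3 label changes by CIP priority only)
Conditions: TEMPO (10 mol %), PhI(OAc)2 (1.1 equiv), CH2Cl2, 0→23 °C
Reagents that add atoms: none
Why: TEMPO/PhI(OAc)2 oxidises the primary alcohol selectively over the hindered secondary one, and the trans epoxide prevents lactol formation.

**Step 12**
Reactants: 15, methyl propiolate
Product: 16, methyl (Z)-2-(hydroxymethyl)-3-iodoacrylate
Conditions: Et2AlI (1.2 equiv), CH2Cl2, −78 °C; HCHO (gas, cracked paraformaldehyde), −78→−40 °C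
Reagents that add atoms: diethylaluminium iodide, CC[Al](I)CC; formaldehyde, C=O
Why: In this β-iodo Morita–Baylis–Hillman reaction, conjugate iodide addition gives an aluminium allenolate whose low-temperature aldol with formaldehyde gives the kinetic Z isomer (I cis to CO2Me).

**Step 13**
Reactants: 14; 16
Product: 17, (2S,3S,4S,5S)-butenolide diol: 3-(hydroxymethyl)furan-2(5H)-one carrying the epoxy-alcohol chain at its C5 position
Conditions: CrCl2 (5 equiv), NiCl2 (1 mol %), DMSO–THF, 23 °C; PPTS (cat.), CH2Cl2 to complete lactonisation
Reagents that add atoms: none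
Why: In this Nozaki–Hiyama–Kishi alkenylation the alkenyl-chromium attacks the aldehyde in the Felkin–Anh sense (anti to the C3–O bond, passing H3, reinforced by the cis C4 methyl). This gives the anti C2/C3 relationship (2S), and the Z-γ-alkoxy ester closes to the butenolide with loss of MeOH.

**Step 14**
Reactants: 17
Product: 18, (2S,3S,4S,5R)-5,17-diacetate
Conditions: AcOH (6 equiv), PPh3 (5 equiv), DIAD (5 equiv), toluene, 0→23 °C
Reagents that add atoms: acetic acid, CC(=O)O (two equivalents incorporated)
Why: This double Mitsunobu esterification converts the primary C17-OH into the leaving-group acetate. SN2 displacement at C5 inverts 5S to 5R, turning the erythro array into the natural threo epoxy acetate with the acetate installed directly.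

**Step 15**
Reactants: 18
Product: 19, seco-alcohol (free C14 primary OH)
Conditions: HF·pyridine, pyridine, THF, 0 °C
Reagents that add atoms: none
Why: Buffered fluoride desilylation removes the primary TBS ether without affecting the acetates, epoxide or butenolide.

**Step 16**
Reactants: 19
Product: 20, michaolide F
Conditions: [Ir(dF(CF3)ppy)2(dtbbpy)]PF6 (2 mol %), quinuclidine (30 mol %), Bu4N·H2PO4 (30 mol %), MeCN (1 mM, flow loop), 450 nm LEDs, 25 °C
Reagents that add atoms: none
Why: Proposed new method: this is a redox-neutral dehydro-allylative macrocyclisation in which excited Ir(III) oxidises quinuclidine to its radical cation, which abstracts the hydridic, phosphate-hydrogen-bond-activated α-C–H of the primary alcohol (C14) in preference to allylic or α-acyloxy C–H; the nucleophilic α-hydroxyalkyl radical adds to the electrophilic β-carbon C1 of the butenolide on the face anti to the C2 side chain (1R, trans-lactone), Ir(II) reduces the C15 α-acyl radical to the lactone enolate, and E1cB loss of the C17 acetate gives the α-methylene group and closes both catalytic cycles (AcOH is the only by-product, and unproductive HAT is reversible, so high dilution wastes no substrate); C14 is set in an open antiperiplanar transition state in which the bulky anionic O–H···phosphate unit points away from the developing enolate (anti to C15), C13 takes the free sector next to H1 and H14 takes the crowded sector between C2 and C15, giving 14R (OH syn to C2); the closest known reaction types are photoredox/quinuclidine/phosphate α-C–H alkylation of alcohols with acrylates and radical addition–elimination on Morita–Baylis–Hillman acetates, neither of which has been shown on a β-substituted endocyclic acceptor or for ring closure.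

**Compound list**
1 | tert-butyl(but-3-yn-1-yloxy)dimethylsilane | C#CCCO[Si](C)(C)C(C)(C)C | starting material
2 | (E)-4-iodo-3-methylbut-3-enyl TBS ether | CC(C)(C)[Si](C)(C)OCC/C(C)=C/I | intermediate
3 | (4-bromobut-1-yn-1-yl)trimethylsilane | C[Si](C)(C)C#CCCBr | starting material
4 | TMS-enyne TBS ether | CC(C)(C)[Si](C)(C)OCC/C(C)=C/CCC#C[Si](C)(C)C | intermediate
5 | terminal enyne TBS ether | CC(C)(C)[Si](C)(C)OCC/C(C)=C/CCC#C | intermediate
6 | (3E,7E)-8-iodo-3,7-dimethylocta-3,7-dienyl TBS ether | CC(C)(C)[Si](C)(C)OCC/C(C)=C/CC/C(C)=C/I | intermediate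
7 | L-(S)-malic acid | O[C@@H](CC(=O)O)C(=O)O | starting material
8 | (S)-2-(2,2-dimethyl-5-oxo-1,3-dioxolan-4-yl)acetic acid | CC1(C)O[C@@H](CC(=O)O)C(=O)O1 | intermediate
9 | (S)-5-dienyl-2,2-dimethyl-1,3-dioxolan-4-one | CC(C)(C)[Si](C)(C)OCC/C(C)=C/CC/C(C)=C/C[C@@H]1OC(C)(C)OC1=O | intermediate
10 | (5S)-α-hydroxy methyl ketone | CC(C)(C)[Si](C)(C)OCC/C(C)=C/CC/C(C)=C/C[C@H](O)C(C)=O | intermediate
11 | (5S)-γ-hydroxy-(E)-enoate | CC(C)(C)[Si](C)(C)OCC/C(C)=C/CC/C(C)=C/C[C@H](O)/C(C)=C/C(=O)OCC | intermediate
12 | (5S)-(E)-ene-2,5-diol | CC(C)(C)[Si](C)(C)OCC/C(C)=C/CC/C(C)=C/C[C@H](O)/C(C)=C/CO | intermediate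
13 | (3S,4S,5S)-epoxy diol | CC(C)(C)[Si](C)(C)OCC/C(C)=C/CC/C(C)=C/C[C@H](O)[C@]1(C)O[C@H]1CO | intermediate
14 | (3R,4S,5S)-epoxy aldehyde | CC(C)(C)[Si](C)(C)OCC/C(C)=C/CC/C(C)=C/C[C@H](O)[C@]1(C)O[C@H]1C=O | intermediate
15 | methyl propiolate | C#CC(=O)OC | starting material
16 | methyl (Z)-2-(hydroxymethyl)-3-iodoacrylate | COC(=O)/C(CO)=C\I | intermediate
17 | (2S,3S,4S,5S)-butenolide diol | CC(C)(C)[Si](C)(C)OCC/C(C)=C/CC/C(C)=C/C[C@H](O)[C@]1(C)O[C@H]1[C@H]2OC(=O)C(CO)=C2 | intermediate
18 | (2S,3S,4S,5R)-5,17-diacetate | CC(C)(C)[Si](C)(C)OCC/C(C)=C/CC/C(C)=C/C[C@@H](OC(C)=O)[C@]1(C)O[C@H]1[C@H]2OC(=O)C(COC(C)=O)=C2 | intermediate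
19 | seco-alcohol | OCC/C(C)=C/CC/C(C)=C/C[C@@H](OC(C)=O)[C@]1(C)O[C@H]1[C@H]2OC(=O)C(COC(C)=O)=C2 | intermediate
20 | michaolide F | C=C1C(=O)O[C@H]2[C@H]1[C@H](O)C/C(C)=C/CC/C(C)=C/C[C@@H](OC(C)=O)[C@]1(C)O[C@@H]21 | target

**Totals**
Total steps: 16, counting the one-pot ester activation/electrolysis as one step.
Longest linear sequence: 14 (1→2→4→5→6→9→10→11→12→13→14→17→18→19→20).

**Three steps most likely to fail**
1. **Step 16 (proposed new macrocyclisation).** The risks are slow 14-membered radical closure, competing HAT at other sites, and low selectivity at C14.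
   - Fallback (known chemistry): from 17, convert C17-OH to the bromide (CBr4/PPh3) before the C5 Mitsunobu, then desilylate and oxidise C14 to the aldehyde (DMP).
   - Close the ring by the established intramolecular CrCl2 or Zn Barbier allylation of a 3-(bromomethyl)butenolide.
   - Its closed chair transition state should give the trans-lactone but the 14S alcohol. Correct this by Mitsunobu inversion with HCO2H followed by mild formate methanolysis.
2. **Step 14 (SN2 inversion at the hindered C5 carbinol with a weak acid).** The risks are elimination or no reaction.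
   - Fallback: run the sequence in the 5R series from D-malic acid and mask O5 as a TBS ether, so that only the C2 hydroxyl binds vanadium.
   - Epoxidation then occurs anti to the OTBS group in the A(1,2)-minimised conformer and gives the threo epoxide directly.
   - Finish with desilylation and simple Ac2O acetylation, with no inversion needed.
3. **Step 13 (NHK on an α,β-epoxy aldehyde).** The risks are modest Felkin selectivity and Cr-induced epoxide damage.
   - Fallback: after the C5 Mitsunobu, add vinylmagnesium bromide to the aldehyde and oxidise the epimeric carbinols to the epoxy enone.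
   - Reduce with Zn(BH4)2 (chelation-controlled, anti epoxy alcohol) to fix C2.
   - Esterify with 2-(acetoxymethyl)acrylic acid and form the butenolide by ring-closing metathesis.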